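# Proposed synthesis of CNP0219585.4 (compound 25) by fluoride displacement at C7a

## Analysis of the target

Compound 25 is a phenylcoumaran neolignan. Ring B is fused to the dihydrofuran ring C, which carries the guaiacyl ring A on C2 and a hydroxymethyl group on C3. Ring B bears a methoxy group on C7 and a 1,2,3-trihydroxypropyl chain (Cα, Cβ, Cγ) on C5. There are four stereocentres in two pairs: C2 (S) and C3 (R) are trans on ring C, and Cα (S) and Cβ (R) form an erythro (anti) diol. Ring B separates the two pairs, so neither can direct the other and each pair needs its own external control element. The sensitive sites are the free para-phenol of ring A with the benzylic C2–O1 bond (quinone methide opening, epimerisation at C2), the benzylic Cα carbinol on an electron-rich ring (ionisation in acid, hydrogenolysis), and five hydroxyl groups of three kinds. The difficulty lies in the 1,2,3,5-tetrasubstituted ring B, the trans ring fusion pattern and the anti diol, all in one absolute configuration. The strategy rests on the fact that C7a is para to C5: with an ester on C5 and fluorine on C7a, an alkoxide on C2 can form the O1–C7a bond by nucleophilic aromatic substitution without touching any bond to C2 or C3.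

## Retrosynthetic reasoning

**25 to 24.** The last disconnection removes only protecting groups. The phenolic benzyl ether, the Cβ benzyl ether and the primary trityl ether of 24 are all benzylic-type C–O bonds, so one hydrogenolysis should release 25 without exposing the free phenol or the Cα carbinol to acid or base.

**24 to 18 and 22.** The Cα–Cβ bond is cut because it joins the two side-chain stereocentres, so one aldol addition sets both. Cutting C5–Cα instead would require an aryl metal at C5 and would give up the C5 carbonyl group on which the ring closure depends. The forward reaction is an anti-selective glycolate aldol between aldehyde 18 and ketene silyl thioacetal 22, and it must be controlled by the reagent because the ring stereocentres are too remote. It gives thioester 23, whose reduction supplies Cγ as the primary alcohol of 24. Reagent 22 comes from acid chloride 19 through thioester 20 and its enolate 21.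

**18 to 16.** Aldehyde 18 is traced back through benzylic alcohol 17 to ester 16. The ester is kept up to this point because it is the acceptor that activates ring B in the key step and, unlike an aldehyde, it is not attacked irreversibly by an alkoxide.

**16 to 14 (key disconnection).** The O1–C7a bond is cut. It is the only ring C bond that can be broken without touching a bond to C2 or C3, so the trans ring problem becomes an acyclic syn relationship in fluoroarene 14. The gain is a ring closure with no stereochemical risk and a ring B that starts as a simple fluorobenzoate. The forward reaction must deliver the C2 alkoxide 15, and only that oxygen, to C7a.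

**14 to 12.** Trityl ether 14 comes from diol 13 by selective protection of the primary hydroxyl, and 13 from aldol adduct 12 by reductive removal of the auxiliary, which returns oxazolidinone 6. The primary oxygen must be blocked by a group that cannot migrate, because it could close an isomeric five-membered ring on the same carbon C7a.

**12 to 8 and 9.** The C2–C3 bond is cut because it joins the two ring stereocentres. A syn aldol between imide 8 and aldehyde 9 (through boron enolate 10 and aldolate 11) sets both in the absolute sense dictated by auxiliary 6.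

**8 to 1.** Imide 8 comes from arylacetic acid 5 and oxazolidinone 6 through mixed anhydride 7. Acid 5 comes from tert-butyl ester 4, made by coupling arylboronate 2 with bromoacetate 3 at the future C3a–C3 bond. Boronate 2 comes from fluorobenzoate 1 by C–H borylation next to fluorine. Fluorine is small enough to allow functionalisation at the adjacent carbon and later serves as the leaving group.

## Alternatives that were turned down

**Alternative 1: oxidative ring contraction of a flavanone.**
- Disconnection: the C3–C3a bond is made by aryl migration. The (2S)-flavanone A1 would be contracted to the dihydrobenzofuran ester A2.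
- Forward key step: a trivalent iodine oxidant under strongly acidic, acetal-forming conditions moves the fused aryl carbon from the carbonyl carbon to the neighbouring methylene carbon. The former carbonyl carbon becomes the exocyclic ester.
- For it: A1 is reached in very few steps from an acetophenone and a vanillin derivative. The ester of A2 is at the right oxidation level for the C3 hydroxymethyl group, and migration anti to the C2 aryl group gives the trans ring. On step count to the bicyclic core this alternative is stronger than the chosen route.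
- Against it: the absolute configuration depends on an enantioselective flavanone synthesis. 2-Aryl chromanones such as A1 can racemise by reversible opening to the chalcone under exactly the acidic conditions of the rearrangement. Migration of the C2 aryl group and dehydrogenation compete, which is why ring A must carry a deactivating sulfonate. A2 carries a bromide at C5 that still has to become an aldehyde in the presence of the C3 ester, and the sulfonate must come off at the end; this uses up the early saving.
- Comparison: the chosen route is longer to the ring system, but it fixes C2 and C3 with a covalently bound auxiliary, has no racemisation channel, and has the C5 carbon at the ester level.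

**Alternative 2: ring B built last by pyranone cycloaddition.**
- Disconnection: C3a–C4 and C7–C7a. Pyranone A3 and the lactone-derived ketene silyl acetal A4 would combine to give the dihydrobenzofuran A5.
- Forward key step: a thermal (4+2) cycloaddition, then decarboxylative cycloreversion and loss of the silyloxy group to aromatise.
- For it: the approach is highly convergent. The substitution pattern of ring B is written into A3, so no arene regiochemistry has to be trusted, and both stereocentres sit in a small lactone before the key step. On convergence and on independence from arene C–H functionalisation it is stronger than the chosen route.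
- Against it: in the primary adduct the future C7a carries two oxygen substituents, the ring oxygen and the silyloxy group. Aromatisation by expulsion of the ring oxygen would open the dihydrofuran. The reacting terminus of A3 bears a donor methoxy group and is hindered. The heating needed puts the allylic stereocentre of A4 at risk. A3 itself needs several steps.
- Comparison: the key step would carry much more risk than an alkoxide–fluoride substitution of a well-known type. The chosen route offers a key step with one possible course and a ring B bought ready-made.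

**Alternative 3: stereoconvergent para-quinone methide closure of O1–C2.**
- Disconnection: the O1–C2 bond. The phenolic diol A6 would close to A7.
- Forward key step: catalytic sulfonic acid ionises the C2 carbinol to a para-quinone methide of ring A, which the ring B phenol traps.
- For it: both C2 epimers converge on the trans ring, so only C3 must be controlled, and no fluorine is needed. On robustness at C2 this alternative is stronger than the chosen route, which must get both centres right in one aldol.
- Against it: the closure needs free phenols on both rings. Phenol protection is therefore needed to build A6 and again on A7 before the side chain is added, which adds several protecting-group operations. The ring B phenol sits para to an ester and is a weak nucleophile. The quinone methide can lose the C3 hydrogen to give a stilbene, which erases the only controlled centre, or it can be trapped intermolecularly.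
- Comparison: the chosen route gives a fully protected product ready for the side-chain work, and its closure proceeds under base with the C3 centre never adjacent to a cation.

Key step: step 8

Assumption: in the Sn(OTf)2/diamine aldol of step 13 the L-proline-derived (S)-diamine is taken to give the (2R,3R) anti adduct with aromatic aldehydes, so the (R)-diamine (from D-proline, recoverable by acid–base extraction) is specified for the required (2S,3S) adduct; the two enantiomers are otherwise interchangeable.

## Route

Step 1
Reactants: 1 methyl 4-fluoro-3-methoxybenzoate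
Product: 2 methyl 4-fluoro-3-methoxy-5-(4,4,5,5-tetramethyl-1,3,2-dioxaborolan-2-yl)benzoate
Conditions: B2pin2 (1.0 equiv), [Ir(OMe)(cod)]2 (1.5 mol %), 4,4'-di-tert-butyl-2,2'-bipyridine (3 mol %), THF, 70 °C
Reagents that add atoms: bis(pinacolato)diboron, CC1(C)OB(OC1(C)C)B1OC(C)(C)C(C)(C)O1
Why: Sterically governed iridium-catalysed aromatic C–H borylation; of the three ring hydrogens one lies between ester and methoxy and one lies next to the ester, whereas the third has only the small fluorine as neighbour and is acidified by it, so boron should enter ortho to fluorine.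

Step 2
Reactants: 2 methyl 4-fluoro-3-methoxy-5-(4,4,5,5-tetramethyl-1,3,2-dioxaborolan-2-yl)benzoate; 3 tert-butyl bromoacetate
Product: 4 methyl 3-(2-tert-butoxy-2-oxoethyl)-4-fluoro-5-methoxybenzoate
Conditions: Pd2(dba)3 (2.5 mol %), P(o-tol)3 (10 mol %), K3PO4, THF/H2O, 50 °C
Reagents that add atoms: none
Why: Suzuki–Miyaura coupling of an arylboronate with an α-bromo ester; zerovalent palladium inserts into the C–Br bond, the resulting palladium enolate transmetalates with the aryl borate and reductive elimination forms the aryl–CH2 bond, while the tert-butyl ester resists hydrolysis and self-condensation.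

Step 3
Reactants: 4 methyl 3-(2-tert-butoxy-2-oxoethyl)-4-fluoro-5-methoxybenzoate
Product: 5 2-[2-fluoro-3-methoxy-5-(methoxycarbonyl)phenyl]acetic acid
Conditions: CF3CO2H/CH2Cl2 (1:3), rt
Reagents that add atoms: none
Why: Acidolysis of a tert-butyl ester through the tert-butyl cation; the methyl benzoate and the aryl fluoride are inert, so the two esters are differentiated.

Step 4
Reactants: 5 2-[2-fluoro-3-methoxy-5-(methoxycarbonyl)phenyl]acetic acid; 6 (4S)-4-benzyl-1,3-oxazolidin-2-one
Product: 8 methyl 3-{2-[(4S)-4-benzyl-2-oxo-1,3-oxazolidin-3-yl]-2-oxoethyl}-4-fluoro-5-methoxybenzoate, via mixed pivalic anhydride 7 (not isolated)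
Conditions: t-BuCOCl, Et3N, THF, –20 °C; then LiCl, 6, –20 °C to rt
Reagents that add atoms: none
Why: N-Acylation through a mixed anhydride; the lithium-coordinated oxazolidinone attacks the less hindered arylacetyl carbonyl of 7, and no organolithium base is needed that would attack the benzoate.

Step 5
Reactants: 8 methyl 3-{2-[(4S)-4-benzyl-2-oxo-1,3-oxazolidin-3-yl]-2-oxoethyl}-4-fluoro-5-methoxybenzoate; 9 4-benzyloxy-3-methoxybenzaldehyde
Product: 12 methyl 3-[(1S,2S)-3-[(4S)-4-benzyl-2-oxo-1,3-oxazolidin-3-yl]-1-(4-benzyloxy-3-methoxyphenyl)-1-hydroxy-3-oxopropan-2-yl]-4-fluoro-5-methoxybenzoate, via (Z)-dibutylboron enolate 10 (not isolated), via dibutylboron aldolate 11 (not isolated)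
Conditions: Bu2BOTf (1.2 equiv), i-Pr2NEt (1.4 equiv), CH2Cl2, –78 to 0 °C; 9, –78 to 0 °C; then pH 7 buffer, MeOH, 30% H2O2, 0 °C
Reagents that add atoms: none
Why: Evans syn aldol; soft enolisation gives the (Z)-boron enolate, which reacts through a chair Zimmerman–Traxler transition state with the auxiliary carbonyl turned away, so the non-enolisable aldehyde approaches the enolate face opposite the benzyl group and both the carbinol carbon (future C2, S) and the aryl-bearing carbon (future C3) are set syn by the (4S)-auxiliary.

Step 6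
Reactants: 12 methyl 3-[(1S,2S)-3-[(4S)-4-benzyl-2-oxo-1,3-oxazolidin-3-yl]-1-(4-benzyloxy-3-methoxyphenyl)-1-hydroxy-3-oxopropan-2-yl]-4-fluoro-5-methoxybenzoate
Product: 13 methyl 3-[(1S,2R)-1-(4-benzyloxy-3-methoxyphenyl)-1,3-dihydroxypropan-2-yl]-4-fluoro-5-methoxybenzoate
Conditions: NaBH4, THF/H2O (4:1), 0 °C to rt
Reagents that add atoms: none
Why: Reductive cleavage of an N-acyl oxazolidinone; hydride attacks the activated exocyclic imide carbonyl and releases 6, whereas a methyl benzoate is not reduced by NaBH4 under these conditions, and the descriptor at the aryl-bearing carbon changes from S to R only through the change in substituent priority.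

Step 7
Reactants: 13 methyl 3-[(1S,2R)-1-(4-benzyloxy-3-methoxyphenyl)-1,3-dihydroxypropan-2-yl]-4-fluoro-5-methoxybenzoate
Product: 14 methyl 3-[(1S,2R)-1-(4-benzyloxy-3-methoxyphenyl)-1-hydroxy-3-(trityloxy)propan-2-yl]-4-fluoro-5-methoxybenzoate
Conditions: Ph3CCl, Et3N, DMAP (cat.), CH2Cl2, rt
Reagents that add atoms: trityl chloride, ClC(c1ccccc1)(c1ccccc1)c1ccccc1
Why: Tritylation through the trityl cation is selective for the primary hydroxyl for steric reasons, which leaves the secondary benzylic hydroxyl as the only free oxygen nucleophile for the ring closure.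

Step 8
Reactants: 14 methyl 3-[(1S,2R)-1-(4-benzyloxy-3-methoxyphenyl)-1-hydroxy-3-(trityloxy)propan-2-yl]-4-fluoro-5-methoxybenzoate
Product: 16 methyl (2S,3R)-2-(4-benzyloxy-3-methoxyphenyl)-7-methoxy-3-(trityloxymethyl)-2,3-dihydro-1-benzofuran-5-carboxylate, via potassium alkoxide 15 (not isolated)
Conditions: KN(SiMe3)2 (1.1 equiv), THF (0.02 M), –20 °C to rt
Reagents that add atoms: none
Why: KN(SiMe3)2 removes the only hydroxyl proton to give potassium alkoxide 15, which adds to C7a ipso to fluorine; the Meisenheimer anion is delocalised onto C5 and into the ester carbonyl, and loss of fluoride restores the aromatic ring (addition–elimination). The closest known reaction type is the intramolecular etherification of carbonyl-activated 2-(2-fluoroaryl)ethanols to 2,3-dihydrobenzofurans. Ring C closes in a 5-exo-trig mode and O1–C7a is the only bond formed. No stereocentre is made or broken: the C2–O and C3–C3a bonds are spectators, so the (1S,2R) syn arrangement of 14 appears as (2S,3R) in 16, with ring A and the trityloxymethyl group trans, which is also their antiperiplanar arrangement in the reacting rotamer. The step needs selectivity for the secondary oxygen; this is secured because the primary oxygen, which could close an isomeric five-membered ring on the same carbon, is held as a trityl ether that cannot migrate under base. It needs the substitution to take place at C7a only, which holds because fluorine is the sole leaving group and sits para to the ester. It needs ring closure to outrun intermolecular attack of the alkoxide on the ester, which high dilution, low temperature and the non-nucleophilic amide base should favour.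

Step 9
Reactants: 16 methyl (2S,3R)-2-(4-benzyloxy-3-methoxyphenyl)-7-methoxy-3-(trityloxymethyl)-2,3-dihydro-1-benzofuran-5-carboxylate
Product: 17 [(2S,3R)-2-(4-benzyloxy-3-methoxyphenyl)-7-methoxy-3-(trityloxymethyl)-2,3-dihydro-1-benzofuran-5-yl]methanol
Conditions: LiAlH4, THF, 0 °C; aqueous NaOH work-up
Reagents that add atoms: none
Why: Hydride reduction of an aromatic ester to the benzylic alcohol; the benzyl, trityl and aryl ethers and both ring stereocentres are inert to LiAlH4.

Step 10
Reactants: 17 [(2S,3R)-2-(4-benzyloxy-3-methoxyphenyl)-7-methoxy-3-(trityloxymethyl)-2,3-dihydro-1-benzofuran-5-yl]methanol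
Product: 18 (2S,3R)-2-(4-benzyloxy-3-methoxyphenyl)-7-methoxy-3-(trityloxymethyl)-2,3-dihydro-1-benzofuran-5-carbaldehyde
Conditions: MnO2 (activated, excess), CH2Cl2, rt
Reagents that add atoms: none
Why: MnO2 oxidises benzylic alcohols selectively on its surface and stops at the aldehyde; the conditions are neutral, so the trityl ether and the C2–O1 bond are not at risk.

Step 11
Reactants: 19 2-(benzyloxy)acetyl chloride
Product: 20 S-ethyl 2-(benzyloxy)ethanethioate
Conditions: EtSH, Et3N, CH2Cl2, 0 °C to rt
Reagents that add atoms: ethanethiol, CCS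
Why: Acylation of a thiol by an acid chloride (addition–elimination at the acyl carbon) gives the thioester needed for enol silane formation.

Step 12
Reactants: 20 S-ethyl 2-(benzyloxy)ethanethioate
Product: 22 (Z)-{[2-(benzyloxy)-1-(ethylsulfanyl)ethenyl]oxy}trimethylsilane, via lithium enolate 21 (not isolated)
Conditions: LiN(iPr)2, THF, –78 °C; Me3SiCl, –78 °C to rt
Reagents that add atoms: chlorotrimethylsilane, C[Si](C)(C)Cl
Why: Kinetic deprotonation of the thioester and O-silylation of the enolate should give the ketene silyl thioacetal with sulfur and benzyloxy cis, the geometry from which the anti-selective Mukaiyama aldol proceeds.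

Step 13
Reactants: 18 (2S,3R)-2-(4-benzyloxy-3-methoxyphenyl)-7-methoxy-3-(trityloxymethyl)-2,3-dihydro-1-benzofuran-5-carbaldehyde; 22 (Z)-{[2-(benzyloxy)-1-(ethylsulfanyl)ethenyl]oxy}trimethylsilane
Product: 23 S-ethyl (2S,3S)-2-(benzyloxy)-3-[(2S,3R)-2-(4-benzyloxy-3-methoxyphenyl)-7-methoxy-3-(trityloxymethyl)-2,3-dihydro-1-benzofuran-5-yl]-3-hydroxypropanethioate
Conditions: Sn(OTf)2 (1.2 equiv), (R)-1-ethyl-2-(piperidin-1-ylmethyl)pyrrolidine (1.4 equiv), Bu2Sn(OAc)2 (1.3 equiv), CH2Cl2, –78 °C; aq. NaHCO3
Reagents that add atoms: none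
Why: Mukaiyama aldol under chiral Lewis acid control; the diamine-bound divalent tin triflate activates the aldehyde and shields one of its faces, and the α-benzyloxy enol silane adds through an open transition state in which tin engages the benzyloxy oxygen, which should give the anti adduct; the diamine alone sets Cα (S) and Cβ, since the ring stereocentres are too far away to bias the addition, and the aldolate is released as the free alcohol on work-up.

Step 14
Reactants: 23 S-ethyl (2S,3S)-2-(benzyloxy)-3-[(2S,3R)-2-(4-benzyloxy-3-methoxyphenyl)-7-methoxy-3-(trityloxymethyl)-2,3-dihydro-1-benzofuran-5-yl]-3-hydroxypropanethioate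
Product: 24 (1S,2R)-2-(benzyloxy)-1-[(2S,3R)-2-(4-benzyloxy-3-methoxyphenyl)-7-methoxy-3-(trityloxymethyl)-2,3-dihydro-1-benzofuran-5-yl]propane-1,3-diol
Conditions: LiBH4, THF, 0 °C to rt
Reagents that add atoms: none
Why: Borohydride reduction of a thioester to the primary alcohol with loss of the thiolate; no other reducible group is present, and the descriptor at Cβ changes from S to R only because the carbonyl carbon becomes a hydroxymethyl group of lower priority.

Step 15
Reactants: 24 (1S,2R)-2-(benzyloxy)-1-[(2S,3R)-2-(4-benzyloxy-3-methoxyphenyl)-7-methoxy-3-(trityloxymethyl)-2,3-dihydro-1-benzofuran-5-yl]propane-1,3-diol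
Product: 25 (1S,2R)-1-[(2S,3R)-2-(4-hydroxy-3-methoxyphenyl)-3-(hydroxymethyl)-7-methoxy-2,3-dihydro-1-benzofuran-5-yl]propane-1,2,3-triol
Conditions: H2 (1 atm), Pd(OH)2/C, EtOAc/EtOH, rt
Reagents that add atoms: none
Why: Catalytic hydrogenolysis cleaves the two benzyl ethers and the trityl ether at their unhindered phenyl-substituted carbons, whereas the Cα carbinol and the C2–O1 bond are secondary benzylic positions on crowded, electron-rich rings and should survive neutral conditions if the reaction is stopped at complete deprotection.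

## Compound list

1 | methyl 4-fluoro-3-methoxybenzoate | COC(=O)c1ccc(F)c(OC)c1 | starting material
2 | methyl 4-fluoro-3-methoxy-5-(4,4,5,5-tetramethyl-1,3,2-dioxaborolan-2-yl)benzoate | COC(=O)c1cc(OC)c(F)c(B2OC(C)(C)C(C)(C)O2)c1 | intermediate
3 | tert-butyl bromoacetate | CC(C)(C)OC(=O)CBr | starting material
4 | methyl 3-(2-tert-butoxy-2-oxoethyl)-4-fluoro-5-methoxybenzoate | COC(=O)c1cc(OC)c(F)c(CC(=O)OC(C)(C)C)c1 | intermediate
5 | 2-[2-fluoro-3-methoxy-5-(methoxycarbonyl)phenyl]acetic acid | COC(=O)c1cc(OC)c(F)c(CC(=O)O)c1 | intermediate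
6 | (4S)-4-benzyl-1,3-oxazolidin-2-one | O=C1N[C@@H](Cc2ccccc2)CO1 | starting material
7 | 2-[2-fluoro-3-methoxy-5-(methoxycarbonyl)phenyl]acetic pivalic anhydride | COC(=O)c1cc(OC)c(F)c(CC(=O)OC(=O)C(C)(C)C)c1 | intermediate (not isolated)
8 | methyl 3-{2-[(4S)-4-benzyl-2-oxo-1,3-oxazolidin-3-yl]-2-oxoethyl}-4-fluoro-5-methoxybenzoate | COC(=O)c1cc(OC)c(F)c(CC(=O)N2[C@@H](Cc3ccccc3)COC2=O)c1 | intermediate
9 | 4-benzyloxy-3-methoxybenzaldehyde | COc1cc(C=O)ccc1OCc1ccccc1 | starting material
10 | (Z)-dibutylboron enolate of 8 | CCCCB(CCCC)O/C(=C\c1cc(C(=O)OC)cc(OC)c1F)N1[C@@H](Cc2ccccc2)COC1=O | intermediate (not isolated)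
11 | dibutylboron aldolate of 12 | COc1cc([C@@H](OB(CCCC)CCCC)[C@@H](C(=O)N2[C@@H](Cc3ccccc3)COC2=O)c2cc(C(=O)OC)cc(OC)c2F)ccc1OCc1ccccc1 | intermediate (not isolated)
12 | methyl 3-[(1S,2S)-3-[(4S)-4-benzyl-2-oxo-1,3-oxazolidin-3-yl]-1-(4-benzyloxy-3-methoxyphenyl)-1-hydroxy-3-oxopropan-2-yl]-4-fluoro-5-methoxybenzoate | COc1cc([C@@H](O)[C@@H](C(=O)N2[C@@H](Cc3ccccc3)COC2=O)c2cc(C(=O)OC)cc(OC)c2F)ccc1OCc1ccccc1 | intermediate
13 | methyl 3-[(1S,2R)-1-(4-benzyloxy-3-methoxyphenyl)-1,3-dihydroxypropan-2-yl]-4-fluoro-5-methoxybenzoate | COc1cc([C@@H](O)[C@@H](CO)c2cc(C(=O)OC)cc(OC)c2F)ccc1OCc1ccccc1 | intermediate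
14 | methyl 3-[(1S,2R)-1-(4-benzyloxy-3-methoxyphenyl)-1-hydroxy-3-(trityloxy)propan-2-yl]-4-fluoro-5-methoxybenzoate | COc1cc([C@@H](O)[C@@H](COC(c2ccccc2)(c2ccccc2)c2ccccc2)c2cc(C(=O)OC)cc(OC)c2F)ccc1OCc1ccccc1 | intermediate
15 | potassium alkoxide of 14 | COc1cc([C@@H]([O-])[C@@H](COC(c2ccccc2)(c2ccccc2)c2ccccc2)c2cc(C(=O)OC)cc(OC)c2F)ccc1OCc1ccccc1.[K+] | intermediate (not isolated)
16 | methyl (2S,3R)-2-(4-benzyloxy-3-methoxyphenyl)-7-methoxy-3-(trityloxymethyl)-2,3-dihydro-1-benzofuran-5-carboxylate | COc1cc([C@H]2Oc3c(OC)cc(C(=O)OC)cc3[C@@H]2COC(c4ccccc4)(c4ccccc4)c4ccccc4)ccc1OCc1ccccc1 | intermediate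
17 | [(2S,3R)-2-(4-benzyloxy-3-methoxyphenyl)-7-methoxy-3-(trityloxymethyl)-2,3-dihydro-1-benzofuran-5-yl]methanol | COc1cc([C@H]2Oc3c(OC)cc(CO)cc3[C@@H]2COC(c4ccccc4)(c4ccccc4)c4ccccc4)ccc1OCc1ccccc1 | intermediate
18 | (2S,3R)-2-(4-benzyloxy-3-methoxyphenyl)-7-methoxy-3-(trityloxymethyl)-2,3-dihydro-1-benzofuran-5-carbaldehyde | COc1cc([C@H]2Oc3c(OC)cc(C=O)cc3[C@@H]2COC(c4ccccc4)(c4ccccc4)c4ccccc4)ccc1OCc1ccccc1 | intermediate
19 | 2-(benzyloxy)acetyl chloride | O=C(Cl)COCc1ccccc1 | starting material
20 | S-ethyl 2-(benzyloxy)ethanethioate | CCSC(=O)COCc1ccccc1 | intermediate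
21 | lithium (Z)-enolate of 20 | CCS/C([O-])=C\OCc1ccccc1.[Li+] | intermediate (not isolated)
22 | (Z)-{[2-(benzyloxy)-1-(ethylsulfanyl)ethenyl]oxy}trimethylsilane | CCS/C(O[Si](C)(C)C)=C\OCc1ccccc1 | intermediate
23 | S-ethyl (2S,3S)-2-(benzyloxy)-3-[(2S,3R)-2-(4-benzyloxy-3-methoxyphenyl)-7-methoxy-3-(trityloxymethyl)-2,3-dihydro-1-benzofuran-5-yl]-3-hydroxypropanethioate | COc1cc([C@H]2Oc3c(OC)cc([C@H](O)[C@H](OCc4ccccc4)C(=O)SCC)cc3[C@@H]2COC(c4ccccc4)(c4ccccc4)c4ccccc4)ccc1OCc1ccccc1 | intermediate
24 | (1S,2R)-2-(benzyloxy)-1-[(2S,3R)-2-(4-benzyloxy-3-methoxyphenyl)-7-methoxy-3-(trityloxymethyl)-2,3-dihydro-1-benzofuran-5-yl]propane-1,3-diol | COc1cc([C@H]2Oc3c(OC)cc([C@H](O)[C@H](OCc4ccccc4)CO)cc3[C@@H]2COC(c4ccccc4)(c4ccccc4)c4ccccc4)ccc1OCc1ccccc1 | intermediate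
25 | (1S,2R)-1-[(2S,3R)-2-(4-hydroxy-3-methoxyphenyl)-3-(hydroxymethyl)-7-methoxy-2,3-dihydro-1-benzofuran-5-yl]propane-1,2,3-triol | COc1cc([C@H]2Oc3c(OC)cc([C@H](O)[C@H](O)CO)cc3[C@@H]2CO)ccc1O | target

## Step count and least certain steps

Total: 15 steps. Longest linear sequence: 13 steps (steps 1 to 10 and 13 to 15); steps 11 and 12 form a two-step side branch.

**Step 8 (key step).**
- Risk: intermolecular attack of the alkoxide on the methyl ester is the most likely failure. It liberates methoxide, which can itself replace fluoride, and the bulky trityl group may slow the reacting rotamer enough for this path to compete.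
- Fallback: it sets out from 14 and returns to the route at 18. LiAlH4 reduces the ester of 14 to the benzylic alcohol (1S,2R)-1-(4-benzyloxy-3-methoxyphenyl)-2-[2-fluoro-5-(hydroxymethyl)-3-methoxyphenyl]-3-(trityloxy)propan-1-ol F1. Aerobic oxidation with [Cu(MeCN)4]OTf, 2,2'-bipyridine, TEMPO and N-methylimidazole converts primary but not secondary alcohols and should give 4-fluoro-3-[(1S,2R)-1-(4-benzyloxy-3-methoxyphenyl)-1-hydroxy-3-(trityloxy)propan-2-yl]-5-methoxybenzaldehyde F2. Cs2CO3 in DMF then closes the same O1–C7a bond on a ring activated by a para formyl group, a stronger acceptor with no exchangeable alkoxy group, and gives aldehyde 18 directly, so that steps 9 and 10 are not needed.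

**Step 13.**
- Risk: poor or reversed facial selectivity with a hindered, electron-rich aldehyde that offers several Lewis-basic sites to tin, incomplete anti selectivity, and loss of the trityl ether to the Lewis acid.
- Fallback: it sets out from 18 and returns at 25, using an asymmetric epoxidation whose sense follows from the tartrate.
  - Wittig reaction of 18 with Ph3P=CHCO2Et gives ethyl (E)-3-[(2S,3R)-2-(4-benzyloxy-3-methoxyphenyl)-7-methoxy-3-(trityloxymethyl)-2,3-dihydro-1-benzofuran-5-yl]prop-2-enoate F3.
  - i-Bu2AlH gives the allylic alcohol (E)-3-[(2S,3R)-2-(4-benzyloxy-3-methoxyphenyl)-7-methoxy-3-(trityloxymethyl)-2,3-dihydro-1-benzofuran-5-yl]prop-2-en-1-ol F4.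
  - Sharpless asymmetric epoxidation with Ti(OiPr)4, D-(–)-diethyl tartrate and t-BuOOH gives the epoxy alcohol [(2R,3R)-3-[(2S,3R)-2-(4-benzyloxy-3-methoxyphenyl)-7-methoxy-3-(trityloxymethyl)-2,3-dihydro-1-benzofuran-5-yl]oxiran-2-yl]methanol F5.
  - Ti(OiPr)4-mediated opening at the benzylic carbon by benzyl alcohol with inversion gives (2R,3S)-3-(benzyloxy)-3-[(2S,3R)-2-(4-benzyloxy-3-methoxyphenyl)-7-methoxy-3-(trityloxymethyl)-2,3-dihydro-1-benzofuran-5-yl]propane-1,2-diol F6.
  - Hydrogenolysis over Pd(OH)2/C as in step 15 gives 25.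

**Step 15.**
- Risk: slow hydrogenolysis of the trityl ether, which prolongs the exposure and invites reductive cleavage of the benzylic C–O bonds at Cα and C2; traces of thiol from step 14 would slow the catalyst further.
- Fallback: it sets out from 18 and returns at 25, exchanging the trityl group before the acid-sensitive carbinol exists.
  - Aqueous AcOH (80%, 40 °C) removes the trityl group and gives (2S,3R)-2-(4-benzyloxy-3-methoxyphenyl)-3-(hydroxymethyl)-7-methoxy-2,3-dihydro-1-benzofuran-5-carbaldehyde F7.
  - BnBr with Ag2O gives (2S,3R)-3-(benzyloxymethyl)-2-(4-benzyloxy-3-methoxyphenyl)-7-methoxy-2,3-dihydro-1-benzofuran-5-carbaldehyde F8.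
  - The aldol with 22 under the conditions of step 13 gives S-ethyl (2S,3S)-2-(benzyloxy)-3-[(2S,3R)-3-(benzyloxymethyl)-2-(4-benzyloxy-3-methoxyphenyl)-7-methoxy-2,3-dihydro-1-benzofuran-5-yl]-3-hydroxypropanethioate F9.
  - LiBH4 gives (1S,2R)-2-(benzyloxy)-1-[(2S,3R)-3-(benzyloxymethyl)-2-(4-benzyloxy-3-methoxyphenyl)-7-methoxy-2,3-dihydro-1-benzofuran-5-yl]propane-1,3-diol F10.
  - A short hydrogenolysis of the three benzyl ethers over Pd/C gives 25.

**Step 2.**
- Risk: protodeboronation of the ortho-fluoro arylboronate in the basic aqueous medium, and homocoupling, may outpace the slow transmetalation with the palladium enolate.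
- Fallback: it sets out from 2 and returns at 4 with the roles of the partners reversed. CuBr2 in MeOH/H2O converts 2 into methyl 3-bromo-4-fluoro-5-methoxybenzoate F11. Negishi-type coupling of F11 with the Reformatsky reagent BrZnCH2CO2tBu (made from 3 and zinc) under Pd2(dba)3/XPhos gives 4.

## Further compounds

F1 | step 8 | (1S,2R)-1-(4-benzyloxy-3-methoxyphenyl)-2-[2-fluoro-5-(hydroxymethyl)-3-methoxyphenyl]-3-(trityloxy)propan-1-ol | COc1cc([C@@H](O)[C@@H](COC(c2ccccc2)(c2ccccc2)c2ccccc2)c2cc(CO)cc(OC)c2F)ccc1OCc1ccccc1
F2 | step 8 | 4-fluoro-3-[(1S,2R)-1-(4-benzyloxy-3-methoxyphenyl)-1-hydroxy-3-(trityloxy)propan-2-yl]-5-methoxybenzaldehyde | COc1cc([C@@H](O)[C@@H](COC(c2ccccc2)(c2ccccc2)c2ccccc2)c2cc(C=O)cc(OC)c2F)ccc1OCc1ccccc1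
F3 | step 13 | ethyl (E)-3-[(2S,3R)-2-(4-benzyloxy-3-methoxyphenyl)-7-methoxy-3-(trityloxymethyl)-2,3-dihydro-1-benzofuran-5-yl]prop-2-enoate | COc1cc([C@H]2Oc3c(OC)cc(/C=C/C(=O)OCC)cc3[C@@H]2COC(c4ccccc4)(c4ccccc4)c4ccccc4)ccc1OCc1ccccc1
F4 | step 13 | (E)-3-[(2S,3R)-2-(4-benzyloxy-3-methoxyphenyl)-7-methoxy-3-(trityloxymethyl)-2,3-dihydro-1-benzofuran-5-yl]prop-2-en-1-ol | COc1cc([C@H]2Oc3c(OC)cc(/C=C/CO)cc3[C@@H]2COC(c4ccccc4)(c4ccccc4)c4ccccc4)ccc1OCc1ccccc1
F5 | step 13 | [(2R,3R)-3-[(2S,3R)-2-(4-benzyloxy-3-methoxyphenyl)-7-methoxy-3-(trityloxymethyl)-2,3-dihydro-1-benzofuran-5-yl]oxiran-2-yl]methanol | COc1cc([C@H]2Oc3c(OC)cc([C@H]5O[C@@H]5CO)cc3[C@@H]2COC(c4ccccc4)(c4ccccc4)c4ccccc4)ccc1OCc1ccccc1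
F6 | step 13 | (2R,3S)-3-(benzyloxy)-3-[(2S,3R)-2-(4-benzyloxy-3-methoxyphenyl)-7-methoxy-3-(trityloxymethyl)-2,3-dihydro-1-benzofuran-5-yl]propane-1,2-diol | COc1cc([C@H]2Oc3c(OC)cc([C@H](OCc4ccccc4)[C@H](O)CO)cc3[C@@H]2COC(c4ccccc4)(c4ccccc4)c4ccccc4)ccc1OCc1ccccc1
F7 | step 15 | (2S,3R)-2-(4-benzyloxy-3-methoxyphenyl)-3-(hydroxymethyl)-7-methoxy-2,3-dihydro-1-benzofuran-5-carbaldehyde | COc1cc([C@H]2Oc3c(OC)cc(C=O)cc3[C@@H]2CO)ccc1OCc1ccccc1
F8 | step 15 | (2S,3R)-3-(benzyloxymethyl)-2-(4-benzyloxy-3-methoxyphenyl)-7-methoxy-2,3-dihydro-1-benzofuran-5-carbaldehyde | COc1cc([C@H]2Oc3c(OC)cc(C=O)cc3[C@@H]2COCc4ccccc4)ccc1OCc1ccccc1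
F9 | step 15 | S-ethyl (2S,3S)-2-(benzyloxy)-3-[(2S,3R)-3-(benzyloxymethyl)-2-(4-benzyloxy-3-methoxyphenyl)-7-methoxy-2,3-dihydro-1-benzofuran-5-yl]-3-hydroxypropanethioate | COc1cc([C@H]2Oc3c(OC)cc([C@H](O)[C@H](OCc4ccccc4)C(=O)SCC)cc3[C@@H]2COCc4ccccc4)ccc1OCc1ccccc1
F10 | step 15 | (1S,2R)-2-(benzyloxy)-1-[(2S,3R)-3-(benzyloxymethyl)-2-(4-benzyloxy-3-methoxyphenyl)-7-methoxy-2,3-dihydro-1-benzofuran-5-yl]propane-1,3-diol | COc1cc([C@H]2Oc3c(OC)cc([C@H](O)[C@H](OCc4ccccc4)CO)cc3[C@@H]2COCc4ccccc4)ccc1OCc1ccccc1
F11 | step 2 | methyl 3-bromo-4-fluoro-5-methoxybenzoate | COC(=O)c1cc(Br)c(F)c(OC)c1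
A1 | alternative 1 | (2S)-6-bromo-8-methoxy-2-(3-methoxy-4-methylsulfonyloxyphenyl)chroman-4-one | COc1cc([C@@H]2CC(=O)c3cc(Br)cc(OC)c3O2)ccc1OS(C)(=O)=O
A2 | alternative 1 | methyl trans-(2S,3S)-5-bromo-7-methoxy-2-(3-methoxy-4-methylsulfonyloxyphenyl)-2,3-dihydro-1-benzofuran-3-carboxylate | COc1cc([C@H]2Oc3c(OC)cc(Br)cc3[C@@H]2C(=O)OC)ccc1OS(C)(=O)=O
A3 | alternative 2 | methyl 3-methoxy-2-oxo-2H-pyran-5-carboxylate | COC(=O)C1=COC(=O)C(OC)=C1
A4 | alternative 2 | tert-butyl{[(2S,3R)-2-(4-benzyloxy-3-methoxyphenyl)-5-(trimethylsilyloxy)-2,3-dihydrofuran-3-yl]methoxy}dimethylsilane | COc1cc([C@H]2OC(O[Si](C)(C)C)=C[C@@H]2CO[Si](C)(C)C(C)(C)C)ccc1OCc1ccccc1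
A5 | alternative 2 | methyl trans-(2S,3R)-2-(4-benzyloxy-3-methoxyphenyl)-3-(tert-butyldimethylsilyloxymethyl)-7-methoxy-2,3-dihydro-1-benzofuran-5-carboxylate | COc1cc([C@H]2Oc3c(OC)cc(C(=O)OC)cc3[C@@H]2CO[Si](C)(C)C(C)(C)C)ccc1OCc1ccccc1
A6 | alternative 3 | methyl 3-[(2R)-1,3-dihydroxy-1-(4-hydroxy-3-methoxyphenyl)propan-2-yl]-4-hydroxy-5-methoxybenzoate (either C1 epimer) | COc1cc(C(O)[C@@H](CO)c2cc(C(=O)OC)cc(OC)c2O)ccc1O
A7 | alternative 3 | methyl trans-(2S,3R)-2-(4-hydroxy-3-methoxyphenyl)-3-(hydroxymethyl)-7-methoxy-2,3-dihydro-1-benzofuran-5-carboxylate | COc1cc([C@H]2Oc3c(OC)cc(C(=O)OC)cc3[C@@H]2CO)ccc1O
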